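**Retrosynthetic overview**

1. Guidongnin 30 comes from the 16-methylene 11,15-dione 28 by two late reductions (C15, then C11); 28 comes from the 17-nor dione 25 and this from diol 24.
2. Key disconnection: C9–C11 (ring C) and C8–C15 (ring D) are cut together. This rests on C8 being alpha and C9 beta to the ring B lactone carbonyl C7, and on C13 carrying two arms (C12–C11 and C16–C15) that are the same CH2CHO group, so the achiral side chain of dialdehyde 22 is desymmetrised in one SmI2 ketyl-enoate/aldol cascade.
3. 22 comes from double ozonolysis of a diallyl lactone, made by C8 alkylation of spirolactone 15 with iodide 4 and selenoxide dehydrogenation.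
4. 15 comes from titanium-mediated epoxide opening and acrylate addition at C10 (ring B) on the ring A methylene lactol ether 12, whose C4 centre comes from a copper-catalysed asymmetric conjugate methylation.
5. Ring order: A, then E (the C6/C19 five-membered ring), then B, then C and D in one step; the exocyclic methylene is added last.

Key step: step 16

Numbering: kaurane numbering is used throughout; ring E is the C6–O–C19 five-membered ring.

Assumption: in step 16 the ketyl oxygen is taken to sit outside the forming ring and the aldolate to be chelated, so 24 is drawn as the C11,C15 bis-epimer of 17-norguidongnin; step 17 erases both centres, so the route holds for any C11/C15 outcome.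

**Route**

Step 1
Reactants: 1 diethyl diallylmalonate
Product: 2 ethyl 2-allylpent-4-enoate
Conditions: LiCl, H2O, DMSO, 170 °C
Reagents that add atoms: none
Why: Krapcho dealkoxycarbonylation of the geminal diester leaves the mono-ester and involves no stereocentre.

Step 2
Reactants: 2 ethyl 2-allylpent-4-enoate
Product: 3 2-allylpent-4-en-1-ol
Conditions: LiAlH4, Et2O, 0 °C
Reagents that add atoms: none
Why: LiAlH4 reduction of the ester gives the primary alcohol and leaves both terminal alkenes untouched.

Step 3
Reactants: 3 2-allylpent-4-en-1-ol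
Product: 4 4-(iodomethyl)hepta-1,6-diene
Conditions: I2, PPh3, imidazole, CH2Cl2, 0 → 23 °C
Reagents that add atoms: iodine, II
Why: Appel-type iodination of the unhindered primary alcohol gives the alkylating agent in which the CH2I carbon is the future C14 and the branch carbon the future C13.

Step 4
Reactants: 5 3-bromocyclohex-2-en-1-one
Product: 6 3-(hydroxymethyl)cyclohex-2-en-1-one
Conditions: Bu3SnCH2OH, Pd(PPh3)4 (5 mol %), 1,4-dioxane, 90 °C
Reagents that add atoms: (tributylstannyl)methanol, CCCC[Sn](CCCC)(CCCC)CO
Why: Stille coupling of the vinylogous acyl bromide with the hydroxymethylstannane places the future C19 on the enone beta carbon (future C4).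

Step 5
Reactants: 6 3-(hydroxymethyl)cyclohex-2-en-1-one
Product: 7 3-{[(tert-butyldimethylsilyl)oxy]methyl}cyclohex-2-en-1-one
Conditions: t-BuMe2SiCl, imidazole, CH2Cl2, 23 °C
Reagents that add atoms: tert-butyldimethylsilyl chloride, CC(C)(C)[Si](C)(C)Cl
Why: silylation protects the primary allylic alcohol so that Me3Al is not consumed and the C19 oxygen is carried to step 8.

Step 6
Reactants: 7 3-{[(tert-butyldimethylsilyl)oxy]methyl}cyclohex-2-en-1-one
Product: 9 (R)-tert-butyldimethyl{[1-methyl-3-(trimethylsilyloxy)cyclohex-2-en-1-yl]methoxy}silane, via aluminium enolate 8 (not isolated)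
Conditions: Me3Al, Cu(O2CC4H3S) (copper thiophene-2-carboxylate, 5 mol %), chiral biphenol-based phosphoramidite (10 mol %, enantiomer that gives R), Et2O, −30 °C; then Me3SiOTf, THF, −30 → 0 °C
Reagents that add atoms: trimethylaluminium, C[Al](C)C; trimethylsilyl trifluoromethanesulfonate, C[Si](C)(C)OS(=O)(=O)C(F)(F)F
Why: copper-catalysed asymmetric conjugate addition of Me3Al to the beta-substituted cyclohexenone creates the C4 quaternary centre under control of the chiral phosphoramidite, and trapping the aluminium enolate on oxygen fixes the enol double bond regiospecifically toward C5.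

Step 7
Reactants: 9 (R)-tert-butyldimethyl{[1-methyl-3-(trimethylsilyloxy)cyclohex-2-en-1-yl]methoxy}silane
Product: 10 (3R)-3-{[(tert-butyldimethylsilyl)oxy]methyl}-2-(dimethoxymethyl)-3-methylcyclohexan-1-one (C2 epimers)
Conditions: HC(OMe)3, Me3SiOTf (10 mol %), CH2Cl2, −78 °C
Reagents that add atoms: trimethyl orthoformate, COC(OC)OC
Why: Mukaiyama-type addition of the silyl enol ether to the dimethoxycarbenium ion from the orthoformate attaches C6 at the aldehyde oxidation level to C5, whose configuration is left open because it is still epimerisable.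

Step 8
Reactants: 10 (3R)-3-{[(tert-butyldimethylsilyl)oxy]methyl}-2-(dimethoxymethyl)-3-methylcyclohexan-1-one
Product: 11 (3aR,7aS)-1-methoxy-3a-methylhexahydro-2-benzofuran-7(1H)-one (cis-fused keto lactol ether; both anomers)
Conditions: camphorsulfonic acid (20 mol %), MeOH, 23 °C
Reagents that add atoms: none
Why: acid methanolysis frees the C19 alcohol, which closes ring E by transacetalisation, and C5 (alpha to the ketone) should equilibrate to the more stable cis-fused bicycle with H5 cis to the C4 methyl.

Step 9
Reactants: 11 (3aR,7aS)-1-methoxy-3a-methylhexahydro-2-benzofuran-7(1H)-one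
Product: 12 (3aR,7aS)-1-methoxy-3a-methyl-7-methylideneoctahydro-2-benzofuran
Conditions: (C5H5)2Ti(CH3)2, toluene, 65 °C, dark
Reagents that add atoms: dimethyltitanocene, [CH3-].[CH3-].[cH-]1cccc1.[cH-]1cccc1.[Ti+4]
Why: Petasis methylenation with the non-basic titanium methylidene converts the hindered enolisable ketone into the C10 exocyclic alkene without epimerising C5 or eliminating the beta-alkoxy group.

Step 10
Reactants: 12 (3aR,7aS)-1-methoxy-3a-methyl-7-methylideneoctahydro-2-benzofuran
Product: 13 C10/C20 spiro-epoxide of 12 (both epimers)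
Conditions: mCPBA, NaHCO3, CH2Cl2, 0 °C
Reagents that add atoms: 3-chloroperoxybenzoic acid, OOC(=O)c1cccc(Cl)c1
Why: buffered Prilezhaev epoxidation of the 1,1-disubstituted alkene spares the acetal, and the epoxide configuration does not matter because C10 becomes a planar radical in the next step.

Step 11
Reactants: 13 C10/C20 spiro-epoxide of 12
Product: 15 saturated spirolactone (ring B closed on C10), via trifluoroethyl hydroxy ester 14 (not isolated)
Conditions: (C5H5)2TiCl2, Zn, THF, 23 °C; then 13, CF3CH2O2CCH=CH2, 2,4,6-collidine·HCl, 0 → 23 °C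
Reagents that add atoms: 2,2,2-trifluoroethyl acrylate, C=CC(=O)OCC(F)(F)F
Why: reductive epoxide opening by trivalent titanium (Nugent–RajanBabu type) gives the tertiary C10 radical, which undergoes Giese addition to the acrylate on the face anti to C6 because the axial C19 blocks the other face (C20 cis and C9 trans to C6), and the titanium alkoxide then lactonises on the activated ester.

Step 12
Reactants: 15 saturated spirolactone; 4 4-(iodomethyl)hepta-1,6-diene
Product: 16 C8-alkylated spirolactone (C8 epimers)
Conditions: LiN(i-Pr)2, THF, −78 °C; then 4, DMPU, −78 → −20 °C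
Reagents that add atoms: none
Why: alkylation of the lithium lactone enolate, the only acidic site in 15, with the primary iodide attaches C14, C13 and both allyl arms to C8, whose configuration is removed in the next step.

Step 13
Reactants: 16 C8-alkylated spirolactone
Product: 19 unsaturated spirolactone (C8=C9; C6 still a lactol ether), via selenide 17 (not isolated), via selenoxide 18 (not isolated)
Conditions: LiN(i-Pr)2, THF, −78 °C; PhSeBr; then NaIO4, NaHCO3, THF/MeOH/H2O, 0 → 23 °C
Reagents that add atoms: none
Why: alpha-selenenylation of the lactone enolate followed by selenoxide syn-elimination toward the ring hydrogen on C9 should give the endocyclic enoate, and periodate is used as oxidant so that the terminal alkenes are not epoxidised.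

Step 14
Reactants: 19 unsaturated spirolactone
Product: 20 bis-lactone diene
Conditions: CrO3, H2SO4, acetone/H2O, 0 °C
Reagents that add atoms: water, O
Why: Jones oxidation hydrolyses the lactol methyl ether and oxidises the lactol to the C6 lactone of ring E without touching the alkenes or the cis ring fusion.

Step 15
Reactants: 20 bis-lactone diene
Product: 22 dialdehyde (ring A unsaturated spiro lactone with a 4-oxo-2-(2-oxoethyl)butyl group on C8), via bis-ozonide 21 (not isolated)
Conditions: O3, CH2Cl2, −78 °C (Sudan Red 7B end point); then PPh3, −78 → 23 °C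
Reagents that add atoms: ozone, O=[O+][O-]
Why: ozonolysis cleaves the two electron-rich monosubstituted alkenes much faster than the electron-poor, hindered trisubstituted enoate, so each allyl arm becomes CH2CHO.

Step 16
Reactants: 22 dialdehyde
Product: 24 11,15-di-epi-17-norguidongnin, via samarium enolate 23 (not isolated)
Conditions: SmI2 (2.3 equiv, 0.1 M in THF) added over 1 h to 22 (5 mM in THF), −78 °C; then −78 → 0 °C; aq. NH4Cl
Reagents that add atoms: none
Why: SmI2 transfers one electron to either formyl group, and the ketyl carbon C11 adds 6-endo-trig to C9, the only polarity-matched site because the tether hangs on the alpha carbon C8; a second electron turns the C8 radical into a trivalent samarium enolate that closes ring D by a 5-exo-trig (enolexo) aldol addition to the formyl carbon C15 of the untouched arm. The closest known reaction type is the SmI2 ketyl-enoate cyclisation/aldol cascade of dialdehydes bearing an unsaturated lactone, which is known on spiro unsaturated delta-lactones of this kind with the same 6-endo first step. C9 is set by attack on the lactone face that carries C1 rather than the C5 branch; C13 and C8 are set together because the spectator arm takes the equatorial site of the chair-like transition state, which places it syn to H9, and that arm can reach the enolate only on the H9 face (through a twist-boat of ring C), so the C8–C15 bond forms cis to H9 as in the target bicyclo[3.2.1]octane. C11 (ketyl oxygen outside, OH cis to H9) and C15 (chelated aldolate, OH syn to the C7 carbonyl) are expected to be epimeric to the target, which does not matter because step 17 oxidises both. The step needs ketyl-enoate addition to beat pinacol coupling of the two formyl groups and the aldol to beat protonation of the enolate; slow inverse addition keeps divalent samarium low so that the reversible ketyl addition to a carbonyl is not trapped while addition to the enoate is irreversible, and no proton source is present until the quench. The two arms sit on a carbon without stereochemistry, so the five stereocentres C8, C9, C11, C13 and C15 all arise here under control of C10.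

Step 17
Reactants: 24 11,15-di-epi-17-norguidongnin
Product: 25 17-norguidongnin-11,15-dione
Conditions: Dess–Martin periodinane, NaHCO3, CH2Cl2, 23 °C
Reagents that add atoms: none
Why: Dess–Martin oxidation takes both secondary alcohols to ketones, which erases the two carbinol centres of the cascade whatever their configuration and leaves the non-enolisable C7/C15 keto lactone intact.

Step 18
Reactants: 25 17-norguidongnin-11,15-dione
Product: 28 11,15-didehydroguidongnin (16-methylene-11,15-dione), via Mannich base 26 (not isolated), via ammonium iodide 27 (not isolated)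
Conditions: LiN(SiMe3)2 (1.05 equiv), THF, −78 °C; [Me2N=CH2]I, −78 → 0 °C; then MeI, CH2Cl2, 23 °C; then aq. NaHCO3, 23 °C
Reagents that add atoms: Eschenmoser's salt, C=[N+](C)C.[I-]
Why: kinetic deprotonation should occur at C16, whose exo C–H on the convex face belongs to a cyclopentanone activated by the C7 lactone, whereas the aligned axial C12–H of the C11 ketone is screened by the axial C10 and C9–H is equatorial, and the enolate then undergoes Mannich reaction with Eschenmoser's salt, quaternisation and Hofmann-type elimination to the exocyclic enone.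

Step 19
Reactants: 28 11,15-didehydroguidongnin
Product: 29 11-dehydroguidongnin (15-alcohol as in the target)
Conditions: NaBH4 (1.0 equiv), CeCl3·7H2O, MeOH/THF, −78 °C
Reagents that add atoms: none
Why: Luche 1,2-reduction is selective for the conjugated C15 ketone over the hindered C11 ketone, and hydride attacks the exo face of ring D, away from ring C, to give the endo 15-alcohol of the target.

Step 20
Reactants: 29 11-dehydroguidongnin
Product: 30 guidongnin
Conditions: Me4NBH(OAc)3, MeCN/AcOH, −20 → 0 °C
Reagents that add atoms: none
Why: in this hydroxyl-directed reduction (Evans–Saksena type) the acetoxyborohydride bound to the endo C15 oxygen delivers hydride to the face of the C11 ketone that looks at the C15–C16 bridge, which gives the equatorial 11-alcohol trans to H9.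

**Compound list**

1 | diethyl diallylmalonate | CCOC(=O)C(CC=C)(CC=C)C(=O)OCC | starting material
2 | ethyl 2-allylpent-4-enoate | CCOC(=O)C(CC=C)CC=C | intermediate
3 | 2-allylpent-4-en-1-ol | OCC(CC=C)CC=C | intermediate
4 | 4-(iodomethyl)hepta-1,6-diene | ICC(CC=C)CC=C | intermediate
5 | 3-bromocyclohex-2-en-1-one | O=C1C=C(Br)CCC1 | starting material
6 | 3-(hydroxymethyl)cyclohex-2-en-1-one | O=C1C=C(CO)CCC1 | intermediate
7 | 3-{[(tert-butyldimethylsilyl)oxy]methyl}cyclohex-2-en-1-one | O=C1C=C(CO[Si](C)(C)C(C)(C)C)CCC1 | intermediate
8 | dimethylaluminium enolate of the (R)-3-methyl-3-(silyloxymethyl)cyclohexanone (not isolated) | C[Al](C)OC1=C[C@](C)(CO[Si](C)(C)C(C)(C)C)CCC1 | intermediate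
9 | (R)-tert-butyldimethyl{[1-methyl-3-(trimethylsilyloxy)cyclohex-2-en-1-yl]methoxy}silane | C[Si](C)(C)OC1=C[C@](C)(CO[Si](C)(C)C(C)(C)C)CCC1 | intermediate
10 | (3R)-3-{[(tert-butyldimethylsilyl)oxy]methyl}-2-(dimethoxymethyl)-3-methylcyclohexan-1-one, C2 (future C5) not defined | O=C1CCC[C@@](C)(CO[Si](C)(C)C(C)(C)C)C1C(OC)OC | intermediate
11 | (3aR,7aS)-1-methoxy-3a-methylhexahydro-2-benzofuran-7(1H)-one, cis-fused, anomeric carbon (C6) not defined | COC1OC[C@]2(C)CCCC(=O)[C@H]12 | intermediate
12 | (3aR,7aS)-1-methoxy-3a-methyl-7-methylideneoctahydro-2-benzofuran, anomeric carbon not defined | COC1OC[C@]2(C)CCCC(=C)[C@H]12 | intermediate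
13 | spiro-epoxide of 12 across C10/C20, epoxide and anomeric centres not defined | COC1OC[C@]2(C)CCCC3(CO3)[C@H]12 | intermediate
14 | 2,2,2-trifluoroethyl 3-[C10-(hydroxymethyl) ring A lactol ether]propanoate, C20 cis and C9 trans to C6 (not isolated; present as its titanium alkoxide) | COC1OC[C@]2(C)CCC[C@@](CO)(CCC(=O)OCC(F)(F)F)[C@H]12 | intermediate
15 | saturated spiro delta-lactone (ring B) on C10 of the ring A lactol ether, C4, C5, C10 as in 30 | COC1OC[C@]2(C)CCC[C@@]3(CCC(=O)OC3)[C@H]12 | intermediate
16 | 15 carrying a 2-allylpent-4-en-1-yl group on C8, C8 not defined | COC1OC[C@]2(C)CCC[C@@]3(CC(CC(CC=C)CC=C)C(=O)OC3)[C@H]12 | intermediate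
17 | C8 phenylselenide of 16 (not isolated) | COC1OC[C@]2(C)CCC[C@@]3(CC(CC(CC=C)CC=C)([Se]c4ccccc4)C(=O)OC3)[C@H]12 | intermediate
18 | selenoxide of 17 (not isolated) | COC1OC[C@]2(C)CCC[C@@]3(CC(CC(CC=C)CC=C)([Se](=O)c4ccccc4)C(=O)OC3)[C@H]12 | intermediate
19 | C8=C9 unsaturated spirolactone with the C8 2-allylpent-4-en-1-yl group, C6 lactol methyl ether | COC1OC[C@]2(C)CCC[C@@]3(C=C(CC(CC=C)CC=C)C(=O)OC3)[C@H]12 | intermediate
20 | bis-lactone diene: 19 with the C6/C19 gamma-lactone in place of the lactol ether | O=C1OC[C@]2(C)CCC[C@@]3(C=C(CC(CC=C)CC=C)C(=O)OC3)[C@H]12 | intermediate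
21 | bis(1,2,4-trioxolane) of 20 (not isolated) | O=C1OC[C@]2(C)CCC[C@@]3(C=C(CC(CC4OCOO4)CC5OCOO5)C(=O)OC3)[C@H]12 | intermediate
22 | dialdehyde: ring A unsaturated spiro delta-lactone with a 4-oxo-2-(2-oxoethyl)butyl group on C8 and the C6/C19 gamma-lactone | O=CCC(CC=O)CC1=C[C@@]4(CCC[C@@]5(C)COC(=O)[C@H]54)COC1=O | intermediate
23 | ring C closed trivalent samarium enolate/alkoxide, spare CH2CHO arm on C13 syn to H9 (not isolated) | O=CC[C@@H]2C[C@H]([O-])[C@H]3[C@@]4(CCC[C@@]5(C)COC(=O)[C@H]54)COC([O-])=C3C2.[Sm+3].[Sm+3].[I-].[I-].[I-].[I-] | intermediate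
24 | 11,15-di-epi-17-norguidongnin: C16 is CH2, 11-OH cis to H9 (axial, facing the C15–C16 bridge), 15-OH exo (syn to the C7 carbonyl) | C1[C@@H]2C[C@H](O)[C@H]3[C@@]4(CCC[C@@]5(C)COC(=O)[C@H]54)COC(=O)[C@]3(C2)[C@H]1O | intermediate
25 | 17-norguidongnin-11,15-dione | C1[C@@H]2CC(=O)[C@H]3[C@@]4(CCC[C@@]5(C)COC(=O)[C@H]54)COC(=O)[C@]3(C2)C1=O | intermediate
26 | 16-(dimethylaminomethyl) derivative of 25, C16 not defined (not isolated) | CN(C)CC1[C@@H]2CC(=O)[C@H]3[C@@]4(CCC[C@@]5(C)COC(=O)[C@H]54)COC(=O)[C@]3(C2)C1=O | intermediate
27 | trimethylammonium iodide of 26 (not isolated) | C[N+](C)(C)CC1[C@@H]2CC(=O)[C@H]3[C@@]4(CCC[C@@]5(C)COC(=O)[C@H]54)COC(=O)[C@]3(C2)C1=O.[I-] | intermediate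
28 | 11,15-didehydroguidongnin (16-methylene-11,15-dione) | C=C1[C@@H]2CC(=O)[C@H]3[C@@]4(CCC[C@@]5(C)COC(=O)[C@H]54)COC(=O)[C@]3(C2)C1=O | intermediate
29 | 11-dehydroguidongnin (11-ketone, 15-OH endo as in 30) | C=C1[C@@H]2CC(=O)[C@H]3[C@@]4(CCC[C@@]5(C)COC(=O)[C@H]54)COC(=O)[C@]3(C2)[C@@H]1O | intermediate
30 | guidongnin | C=C1[C@@H]2C[C@@H](O)[C@H]3[C@@]4(CCC[C@@]5(C)COC(=O)[C@H]54)COC(=O)[C@]3(C2)[C@@H]1O | target

**Step count and risks**

Total step count: 20. Longest linear sequence: 17 steps (steps 4 to 20, from 5); steps 1 to 3 make iodide 4.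

Step 16. Two processes may spoil it. The trivalent samarium enolate may be lost before ring D closes, by protonation or by Claisen-type attack on the C6 lactone carbonyl, because the 5-exo aldol must pass through a twist-boat of ring C. Pinacol coupling of the two formyl groups to a cyclopentanediol may also compete with the 6-endo ketyl addition; the slow inverse addition is meant to suppress this. The fallback keeps the desymmetrising ketyl closure but closes ring D in a separate, known operation. It therefore answers the first failure mode only; it does not help if pinacol coupling dominates. It sets out from 22 and comes back at 25. SmI2 (2.1 equiv, slow addition) with t-BuOH in THF at −78 °C stops the sequence after ring C and should give hydroxy aldehyde F1. Wittig methylenation with Ph3P=CH2 turns the spare formylmethyl arm into an allyl group, giving allyl lactone F2. KN(SiMe3)2 and t-BuMe2SiCl give the silyl ether ketene acetal F3. Pd(OAc)2 with AcOH in DMSO at 45 °C closes ring D by oxidative cyclisation of the ketene acetal onto the alkene (mediated by divalent palladium, 5-exo), giving the C15-methylene bicycle F4. Ozonolysis gives silyloxy ketone F5, HF·pyridine gives hydroxy ketone F6, and Dess–Martin oxidation returns 25.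

Step 18. Enolisation may not be regioselective: deprotonation at C12 of the C11 ketone would methylenate the wrong ring, and a C9–C11 enolate could epimerise C9. The fallback removes the second ketone during the methylenation; it sets out from 24 and comes back at 28. Et3SiOTf and 2,6-lutidine give the bis(triethylsilyl) ether F7. Pyridinium p-toluenesulfonate in MeOH cleaves the exposed exo 15-O-silyl group first, giving the mono-silyl ether F8 in which the buried axial 11-oxygen stays protected. Dess–Martin oxidation gives ketone F9, whose only enolisable ketone position is C16. The same LiN(SiMe3)2/Eschenmoser's salt/MeI/NaHCO3 sequence gives silyloxy enone F10, HF·pyridine gives hydroxy enone F11, and Dess–Martin oxidation returns 28.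

Step 20. Hydride delivery from the C15 oxygen passes through a larger ring than in a beta-hydroxy ketone and may be slow. Uncontrolled external attack would then give poor facial selectivity at C11 and some of the axial 11-epimer. The fallback changes the control element from hydride delivery to electron transfer under thermodynamic control; it sets out from 29 and ends at 30 without a new compound. SmI2 with MeOH in THF at 23 °C reduces the ketone through its ketyl, which should protonate to the more stable equatorial alcohol (trans to H9), and leaves the lactones alone because no water or amine activator is present.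

**Further compounds**

F1 | step 16 | ring C closed hydroxy aldehyde (C8–H, C8 not defined; 11-OH cis to H9; CH2CHO arm on C13 syn to H9) | O=CC[C@@H]2C[C@H](O)[C@H]3[C@@]4(CCC[C@@]5(C)COC(=O)[C@H]54)COC(=O)C3C2
F2 | step 16 | allyl lactone (F1 with the arm as CH2CH=CH2) | C=CC[C@@H]2C[C@H](O)[C@H]3[C@@]4(CCC[C@@]5(C)COC(=O)[C@H]54)COC(=O)C3C2
F3 | step 16 | 11-O-tert-butyldimethylsilyl ether and O-silyl ketene acetal (C7=C8) of F2 | C=CC[C@@H]2C[C@H](O[Si](C)(C)C(C)(C)C)[C@H]3[C@@]4(CCC[C@@]5(C)COC(=O)[C@H]54)COC(O[Si](C)(C)C(C)(C)C)=C3C2
F4 | step 16 | ring D closed 11-silyl ether with an exocyclic methylene on C15 | C1[C@@H]2C[C@H](O[Si](C)(C)C(C)(C)C)[C@H]3[C@@]4(CCC[C@@]5(C)COC(=O)[C@H]54)COC(=O)[C@]3(C2)C1=C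
F5 | step 16 | 11-O-tert-butyldimethylsilyl-11-epi-17-norguidongnin-15-one | C1[C@@H]2C[C@H](O[Si](C)(C)C(C)(C)C)[C@H]3[C@@]4(CCC[C@@]5(C)COC(=O)[C@H]54)COC(=O)[C@]3(C2)C1=O
F6 | step 16 | 11-epi-17-norguidongnin-15-one (11-OH cis to H9) | C1[C@@H]2C[C@H](O)[C@H]3[C@@]4(CCC[C@@]5(C)COC(=O)[C@H]54)COC(=O)[C@]3(C2)C1=O
F7 | step 18 | 11,15-bis(triethylsilyl) ether of 24 | C1[C@@H]2C[C@H](O[Si](CC)(CC)CC)[C@H]3[C@@]4(CCC[C@@]5(C)COC(=O)[C@H]54)COC(=O)[C@]3(C2)[C@H]1O[Si](CC)(CC)CC
F8 | step 18 | 11-O-triethylsilyl ether of 24 with free 15-OH | C1[C@@H]2C[C@H](O[Si](CC)(CC)CC)[C@H]3[C@@]4(CCC[C@@]5(C)COC(=O)[C@H]54)COC(=O)[C@]3(C2)[C@H]1O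
F9 | step 18 | 11-O-triethylsilyl-11-epi-17-norguidongnin-15-one | C1[C@@H]2C[C@H](O[Si](CC)(CC)CC)[C@H]3[C@@]4(CCC[C@@]5(C)COC(=O)[C@H]54)COC(=O)[C@]3(C2)C1=O
F10 | step 18 | 11-O-triethylsilyl-11-epi-15-dehydroguidongnin (16-methylene-15-one) | C=C1[C@@H]2C[C@H](O[Si](CC)(CC)CC)[C@H]3[C@@]4(CCC[C@@]5(C)COC(=O)[C@H]54)COC(=O)[C@]3(C2)C1=O
F11 | step 18 | 11-epi-15-dehydroguidongnin (16-methylene-15-one, 11-OH cis to H9) | C=C1[C@@H]2C[C@H](O)[C@H]3[C@@]4(CCC[C@@]5(C)COC(=O)[C@H]54)COC(=O)[C@]3(C2)C1=O
F0 | step 20 | none | none
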